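**Retrosynthetic overview**

1. Target 23 comes from the hexa-O-benzyl 4'-O-acetyl biflavonoid 21 by hydrogenolysis and acidic deacetylation, so no base touches the flavanone.
2. 21 comes from the acyclic tetraaryl di-tert-butyl ester 18 by cutting both aryl ketone bonds C4–C4a, one in ring C of the flavanone and one in ring C of the flavone (forward: a double intramolecular Friedel–Crafts acylation). Enabling feature: in each half C4a is the ring A carbon ortho to the ring oxygen O1 of a 5,7-dioxygenated ring A, so each precursor aryl ether has two equivalent ortho carbons activated by three oxygens; in the flavanone half the C6–C6' biaryl bond lies para to O1 on the local mirror axis, so closure at either ortho carbon can give only the 6-linked isomer.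
3. 18 comes from phenol 12 and the (S)-β-hydroxy ester 17 by Mitsunobu etherification with inversion, which sets C2 as R; 17 comes from β-keto ester 16 by asymmetric transfer hydrogenation.
4. 12 comes from aryl bromide 7 and the arylzinc made from silyl ether 8 (directed metalation, Negishi coupling); 7 comes from arylpropiolate 5 and 3,5-bis(benzyloxy)phenol 6 (oxa-Michael addition); 5 comes from 3,4-bis(benzyloxy)benzaldehyde 1.
5. Ring order: all four benzene rings are purchased; no heterocycle exists until step 11, where ring C of the flavanone and ring C of the flavone close in the same operation.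

Key step: step 11

Remark: the target defines no configuration for the tri-ortho-substituted C6–C6' biaryl axis, so it is treated as configurationally labile and biaryl intermediates carry no axial descriptor; the enol ether of 7 is drawn as the Z isomer expected from anti addition, and any E isomer can be carried on because step 11 converges both.

**Route**

Step 1
Reactants: 1 3,4-bis(benzyloxy)benzaldehyde
Product: 2 4,5-bis(benzyloxy)-2-bromobenzaldehyde
Conditions: Br2, NaOAc, AcOH, rt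
Reagents that add atoms: bromine, BrBr
Why: Electrophilic aromatic bromination should occur at position 6 (para to the 3-benzyloxy group, ortho to the formyl group), as with other 3,4-dialkoxybenzaldehydes, and the acetate buffer keeps HBr from cleaving the benzyl ethers.

Step 2
Reactants: 2 4,5-bis(benzyloxy)-2-bromobenzaldehyde
Product: 3 1,2-bis(benzyloxy)-4-bromo-5-ethynylbenzene
Conditions: dimethyl (1-diazo-2-oxopropyl)phosphonate, K2CO3, MeOH/THF, rt
Reagents that add atoms: dimethyl (1-diazo-2-oxopropyl)phosphonate, CC(=O)C(=[N+]=[N-])P(=O)(OC)OC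
Why: Seyferth–Gilbert homologation with the Bestmann–Ohira reagent converts the aldehyde into the terminal alkyne under mild carbonate conditions that leave the aryl bromide and benzyl ethers untouched.

Step 3
Reactants: 3 1,2-bis(benzyloxy)-4-bromo-5-ethynylbenzene
Product: 5 tert-butyl 3-[4,5-bis(benzyloxy)-2-bromophenyl]prop-2-ynoate, via lithium acetylide 4 (not isolated)
Conditions: LiN(SiMe3)2, THF, -78 °C; then Boc2O, -78 to 0 °C
Reagents that add atoms: di-tert-butyl dicarbonate, CC(C)(C)OC(=O)OC(=O)OC(C)(C)C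
Why: Deprotonation of the terminal alkyne by an amide base (which, unlike an alkyllithium, does not exchange the aryl bromide) followed by C-acylation of the acetylide with Boc2O is a standard preparation of tert-butyl alkynoates.

Step 4
Reactants: 5 tert-butyl 3-[4,5-bis(benzyloxy)-2-bromophenyl]prop-2-ynoate; 6 3,5-bis(benzyloxy)phenol
Product: 7 tert-butyl (2Z)-3-[4,5-bis(benzyloxy)-2-bromophenyl]-3-[3,5-bis(benzyloxy)phenoxy]prop-2-enoate
Conditions: K2CO3, DMF, 60 °C
Reagents that add atoms: none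
Why: Base-mediated oxa-Michael addition (hydroaryloxylation) of the phenoxide to the β-carbon of the arylpropiolate should give the 3-aryloxycinnamate, and the symmetric phenol has only one kind of hydroxyl group.

Step 5
Reactants: 6 3,5-bis(benzyloxy)phenol
Product: 8 [3,5-bis(benzyloxy)phenoxy]tri(propan-2-yl)silane
Conditions: TIPSCl, imidazole, DMF, rt
Reagents that add atoms: chlorotri(propan-2-yl)silane, CC(C)[Si](Cl)(C(C)C)C(C)C
Why: Standard silylation of a phenol installs a bulky, poorly coordinating silyloxy group that should steer the later metalation away from its own ortho positions.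

Step 6
Reactants: 8 [3,5-bis(benzyloxy)phenoxy]tri(propan-2-yl)silane; 7 tert-butyl (2Z)-3-[4,5-bis(benzyloxy)-2-bromophenyl]-3-[3,5-bis(benzyloxy)phenoxy]prop-2-enoate
Product: 11 tert-butyl (2Z)-3-[4,5-bis(benzyloxy)-2-{2,6-bis(benzyloxy)-4-[tri(propan-2-yl)silyloxy]phenyl}phenyl]-3-[3,5-bis(benzyloxy)phenoxy]prop-2-enoate, via aryllithium 9 (not isolated), via arylzinc chloride 10 (not isolated)
Conditions: n-BuLi, TMEDA, Et2O, 0 °C; ZnCl2 (THF), 0 °C to rt; then 7, Pd2(dba)3, RuPhos, THF, 60 °C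
Reagents that add atoms: none
Why: Directed ortho metalation should occur at the ring carbon flanked by the two benzyloxy groups (the most acidic C–H, doubly coordinated and remote from the silyl ether), and transmetalation to zinc followed by Negishi cross-coupling under a dialkylbiarylphosphine–palladium catalyst is an established way to tri-ortho-substituted biaryls that tolerates the ester and enol ether.

Step 7
Reactants: 11 tert-butyl (2Z)-3-[4,5-bis(benzyloxy)-2-{2,6-bis(benzyloxy)-4-[tri(propan-2-yl)silyloxy]phenyl}phenyl]-3-[3,5-bis(benzyloxy)phenoxy]prop-2-enoate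
Product: 12 tert-butyl (2Z)-3-{4,5-bis(benzyloxy)-2-[2,6-bis(benzyloxy)-4-hydroxyphenyl]phenyl}-3-[3,5-bis(benzyloxy)phenoxy]prop-2-enoate
Conditions: Bu4NF, AcOH, THF, 0 °C
Reagents that add atoms: none
Why: Fluoride-mediated desilylation of the aryl silyl ether, buffered with acetic acid, should free the single phenol that lies para to the biaryl bond without letting a phenoxide attack the acrylate.

Step 8
Reactants: 13 4-(chlorocarbonyl)phenyl acetate; 14 2,2-dimethyl-1,3-dioxane-4,6-dione (Meldrum's acid)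
Product: 16 tert-butyl 3-[4-(acetyloxy)phenyl]-3-oxopropanoate, via acyl Meldrum's acid 15 (not isolated)
Conditions: pyridine, CH2Cl2, 0 °C to rt; then t-BuOH, toluene, 90 °C
Reagents that add atoms: tert-butanol, CC(C)(C)O
Why: C-acylation of Meldrum's acid followed by thermal alcoholysis (acylketene formation, trapping by tert-butanol, loss of acetone and CO2) is a standard β-keto ester synthesis that the aryl acetate should tolerate.

Step 9
Reactants: 16 tert-butyl 3-[4-(acetyloxy)phenyl]-3-oxopropanoate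
Product: 17 tert-butyl (3S)-3-[4-(acetyloxy)phenyl]-3-hydroxypropanoate
Conditions: RuCl(p-cymene)[(S,S)-TsDPEN] (1 mol %), HCO2H/Et3N (5:2), rt
Reagents that add atoms: none
Why: Noyori-type asymmetric transfer hydrogenation of the aryl ketone sets the carbinol stereocenter, the (S,S)-TsDPEN ligand delivering hydride to the face that gives the (S)-benzylic alcohol, as with acetophenone-type substrates.

Step 10
Reactants: 12 tert-butyl (2Z)-3-{4,5-bis(benzyloxy)-2-[2,6-bis(benzyloxy)-4-hydroxyphenyl]phenyl}-3-[3,5-bis(benzyloxy)phenoxy]prop-2-enoate; 17 tert-butyl (3S)-3-[4-(acetyloxy)phenyl]-3-hydroxypropanoate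
Product: 18 tert-butyl (2Z)-3-{2-[4-({(1R)-1-[4-(acetyloxy)phenyl]-3-tert-butoxy-3-oxopropyl}oxy)-2,6-bis(benzyloxy)phenyl]-4,5-bis(benzyloxy)phenyl}-3-[3,5-bis(benzyloxy)phenoxy]prop-2-enoate
Conditions: PPh3, DIAD, toluene, 0 °C to rt
Reagents that add atoms: none
Why: Mitsunobu etherification of the phenol with the secondary benzylic alcohol proceeds by SN2 displacement of the oxyphosphonium group with inversion, turning (S)-17 into the (R)-aryl ether that becomes C2 of the flavanone, while the electron-poor 4-acetoxyphenyl group disfavours ionization.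

Step 11
Reactants: 18 tert-butyl (2Z)-3-{2-[4-({(1R)-1-[4-(acetyloxy)phenyl]-3-tert-butoxy-3-oxopropyl}oxy)-2,6-bis(benzyloxy)phenyl]-4,5-bis(benzyloxy)phenyl}-3-[3,5-bis(benzyloxy)phenoxy]prop-2-enoate
Product: 21 4-[(2R)-5,7-bis(benzyloxy)-6-{4,5-bis(benzyloxy)-2-[5,7-bis(benzyloxy)-4-oxo-4H-chromen-2-yl]phenyl}-4-oxo-3,4-dihydro-2H-chromen-2-yl]phenyl acetate, via diacid 19 (not isolated), via bis(trifluoroacetic) mixed anhydride 20 (not isolated)
Conditions: TFA/CH2Cl2 (1:3), 0 °C to rt; evaporate; then TFAA, CH2Cl2, 0 °C to rt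
Reagents that add atoms: none
Why: TFA first removes both tert-butyl groups (2-methylpropene leaves), TFAA then converts both acids of 19 into the mixed anhydrides of 20, and each ionizes, helped by the liberated TFA, to an acylium-type electrophile that attacks the arene carbon ortho to its ether oxygen; this is intramolecular Friedel–Crafts acylation, the classical route to chroman-4-ones from 3-aryloxypropanoic acids and to flavones from 3-aryloxycinnamic acids, here run on both acids in one flask. Ring C of the flavanone closes as a six-membered ring, exo at the saturated acyl carbon, forming C4–C4a on the central ring, and ring C of the flavone closes in the same mode through the vinylogous acylium of the aryloxyacrylate, whose ketene-like resonance form lets the C2–C3 bond rotate so that E and Z isomers converge. No new stereocenter is formed, and C2 of the flavanone, set in step 10, should be retained because the electron-poor 4-acetoxyphenyl group disfavours ionization of the benzylic C–O bond and no base is present. Regioselectivity rests on symmetry: in each aryl ether the two carbons ortho to the ether oxygen are equivalent and are the only ones that can reach the acyl carbon through a six-membered transition state, and on the central ring the biaryl bond is para to that oxygen, so only the 6-linked flavanone can form. The two acyl groups cannot cross over because each has only its own arene within reach, and each new carbonyl deactivates its ring against further acylation.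

Step 12
Reactants: 21 4-[(2R)-5,7-bis(benzyloxy)-6-{4,5-bis(benzyloxy)-2-[5,7-bis(benzyloxy)-4-oxo-4H-chromen-2-yl]phenyl}-4-oxo-3,4-dihydro-2H-chromen-2-yl]phenyl acetate
Product: 23 (2R)-6-[2-(5,7-dihydroxy-4-oxo-4H-chromen-2-yl)-4,5-dihydroxyphenyl]-5,7-dihydroxy-2-(4-hydroxyphenyl)-2,3-dihydro-4H-chromen-4-one, via hexaphenol acetate 22 (not isolated)
Conditions: H2 (1 atm), 10% Pd/C, THF/MeOH, rt; filter; then HCl (1.25 M in MeOH), rt
Reagents that add atoms: none
Why: Catalytic hydrogenolysis of the six benzyl ethers under neutral conditions should spare the flavone C2–C3 double bond and the flavanone and cannot epimerize C2, and acid-catalysed transesterification then removes the aryl acetate without the base that would open the flavanone ring.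

**Compound list**

1 | 3,4-bis(benzyloxy)benzaldehyde | O=Cc1ccc(OCc2ccccc2)c(OCc2ccccc2)c1 | starting material
2 | 4,5-bis(benzyloxy)-2-bromobenzaldehyde | O=Cc1cc(OCc2ccccc2)c(OCc2ccccc2)cc1Br | intermediate
3 | 1,2-bis(benzyloxy)-4-bromo-5-ethynylbenzene | C#Cc1cc(OCc2ccccc2)c(OCc2ccccc2)cc1Br | intermediate
4 | lithium [4,5-bis(benzyloxy)-2-bromophenyl]ethynide | [Li]C#Cc1cc(OCc2ccccc2)c(OCc2ccccc2)cc1Br | intermediate
5 | tert-butyl 3-[4,5-bis(benzyloxy)-2-bromophenyl]prop-2-ynoate | CC(C)(C)OC(=O)C#Cc1cc(OCc2ccccc2)c(OCc2ccccc2)cc1Br | intermediate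
6 | 3,5-bis(benzyloxy)phenol | Oc1cc(OCc2ccccc2)cc(OCc2ccccc2)c1 | starting material
7 | tert-butyl (2Z)-3-[4,5-bis(benzyloxy)-2-bromophenyl]-3-[3,5-bis(benzyloxy)phenoxy]prop-2-enoate | CC(C)(C)OC(=O)/C=C(\Oc1cc(OCc2ccccc2)cc(OCc2ccccc2)c1)c1cc(OCc2ccccc2)c(OCc2ccccc2)cc1Br | intermediate
8 | [3,5-bis(benzyloxy)phenoxy]tri(propan-2-yl)silane | CC(C)[Si](Oc1cc(OCc2ccccc2)cc(OCc2ccccc2)c1)(C(C)C)C(C)C | intermediate
9 | {2,6-bis(benzyloxy)-4-[tri(propan-2-yl)silyloxy]phenyl}lithium | [Li]c1c(OCc2ccccc2)cc(O[Si](C(C)C)(C(C)C)C(C)C)cc1OCc1ccccc1 | intermediate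
10 | {2,6-bis(benzyloxy)-4-[tri(propan-2-yl)silyloxy]phenyl}zinc chloride | Cl[Zn]c1c(OCc2ccccc2)cc(O[Si](C(C)C)(C(C)C)C(C)C)cc1OCc1ccccc1 | intermediate
11 | tert-butyl (2Z)-3-[4,5-bis(benzyloxy)-2-{2,6-bis(benzyloxy)-4-[tri(propan-2-yl)silyloxy]phenyl}phenyl]-3-[3,5-bis(benzyloxy)phenoxy]prop-2-enoate | CC(C)(C)OC(=O)/C=C(\Oc1cc(OCc2ccccc2)cc(OCc2ccccc2)c1)c1cc(OCc2ccccc2)c(OCc2ccccc2)cc1-c1c(OCc2ccccc2)cc(O[Si](C(C)C)(C(C)C)C(C)C)cc1OCc1ccccc1 | intermediate
12 | tert-butyl (2Z)-3-{4,5-bis(benzyloxy)-2-[2,6-bis(benzyloxy)-4-hydroxyphenyl]phenyl}-3-[3,5-bis(benzyloxy)phenoxy]prop-2-enoate | CC(C)(C)OC(=O)/C=C(\Oc1cc(OCc2ccccc2)cc(OCc2ccccc2)c1)c1cc(OCc2ccccc2)c(OCc2ccccc2)cc1-c1c(OCc2ccccc2)cc(O)cc1OCc1ccccc1 | intermediate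
13 | 4-(chlorocarbonyl)phenyl acetate | CC(=O)Oc1ccc(C(=O)Cl)cc1 | starting material
14 | 2,2-dimethyl-1,3-dioxane-4,6-dione (Meldrum's acid) | CC1(C)OC(=O)CC(=O)O1 | starting material
15 | 4-[(2,2-dimethyl-4,6-dioxo-1,3-dioxan-5-ylidene)(hydroxy)methyl]phenyl acetate | CC(=O)Oc1ccc(C(O)=C2C(=O)OC(C)(C)OC2=O)cc1 | intermediate
16 | tert-butyl 3-[4-(acetyloxy)phenyl]-3-oxopropanoate | CC(=O)Oc1ccc(C(=O)CC(=O)OC(C)(C)C)cc1 | intermediate
17 | tert-butyl (3S)-3-[4-(acetyloxy)phenyl]-3-hydroxypropanoate | CC(C)(C)OC(=O)C[C@@H](c1ccc(OC(C)=O)cc1)O | intermediate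
18 | tert-butyl (2Z)-3-{2-[4-({(1R)-1-[4-(acetyloxy)phenyl]-3-tert-butoxy-3-oxopropyl}oxy)-2,6-bis(benzyloxy)phenyl]-4,5-bis(benzyloxy)phenyl}-3-[3,5-bis(benzyloxy)phenoxy]prop-2-enoate | CC(C)(C)OC(=O)C[C@H](c1ccc(OC(C)=O)cc1)Oc1cc(OCc2ccccc2)c(-c2cc(OCc3ccccc3)c(OCc3ccccc3)cc2/C(Oc2cc(OCc3ccccc3)cc(OCc3ccccc3)c2)=C/C(=O)OC(C)(C)C)c(OCc2ccccc2)c1 | intermediate
19 | (3R)-3-[4-(acetyloxy)phenyl]-3-{3,5-bis(benzyloxy)-4-[4,5-bis(benzyloxy)-2-{(1Z)-1-[3,5-bis(benzyloxy)phenoxy]-2-carboxyethenyl}phenyl]phenoxy}propanoic acid | OC(=O)C[C@H](c1ccc(OC(C)=O)cc1)Oc1cc(OCc2ccccc2)c(-c2cc(OCc3ccccc3)c(OCc3ccccc3)cc2/C(Oc2cc(OCc3ccccc3)cc(OCc3ccccc3)c2)=C/C(=O)O)c(OCc2ccccc2)c1 | intermediate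
20 | bis(trifluoroacetic) mixed anhydride of diacid 19 | FC(F)(F)C(=O)OC(=O)C[C@H](c1ccc(OC(C)=O)cc1)Oc1cc(OCc2ccccc2)c(-c2cc(OCc3ccccc3)c(OCc3ccccc3)cc2/C(Oc2cc(OCc3ccccc3)cc(OCc3ccccc3)c2)=C/C(=O)OC(=O)C(F)(F)F)c(OCc2ccccc2)c1 | intermediate
21 | 4-[(2R)-5,7-bis(benzyloxy)-6-{4,5-bis(benzyloxy)-2-[5,7-bis(benzyloxy)-4-oxo-4H-chromen-2-yl]phenyl}-4-oxo-3,4-dihydro-2H-chromen-2-yl]phenyl acetate | O=C1C[C@H](c2ccc(OC(C)=O)cc2)Oc2cc(OCc3ccccc3)c(-c3cc(OCc4ccccc4)c(OCc4ccccc4)cc3-c3cc(=O)c4c(OCc5ccccc5)cc(OCc5ccccc5)cc4o3)c(OCc3ccccc3)c21 | intermediate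
22 | 4-[(2R)-6-[2-(5,7-dihydroxy-4-oxo-4H-chromen-2-yl)-4,5-dihydroxyphenyl]-5,7-dihydroxy-4-oxo-3,4-dihydro-2H-chromen-2-yl]phenyl acetate | O=C1C[C@H](c2ccc(OC(C)=O)cc2)Oc2cc(O)c(-c3cc(O)c(O)cc3-c3cc(=O)c4c(O)cc(O)cc4o3)c(O)c21 | intermediate
23 | (2R)-6-[2-(5,7-dihydroxy-4-oxo-4H-chromen-2-yl)-4,5-dihydroxyphenyl]-5,7-dihydroxy-2-(4-hydroxyphenyl)-2,3-dihydro-4H-chromen-4-one (CNP0168406.2) | O=C1C[C@H](c2ccc(O)cc2)Oc2cc(O)c(-c3cc(O)c(O)cc3-c3cc(=O)c4c(O)cc(O)cc4o3)c(O)c21 | target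

**Step count and risks**

Total step count: 12. Longest linear sequence: 9 steps (1, 2, 3, 4, 6, 7, 10, 11, 12).

Steps most likely to fail:

Step 6. The alkyllithium may deprotonate a benzylic OCH2 position, followed by Wittig rearrangement, instead of the ring carbon between the two benzyloxy groups, and the doubly ortho-substituted arylzinc may transmetalate and couple slowly. Fallback (halogen–metal exchange in place of C–H metalation): starting from 6, para bromination with NBS (CH2Cl2, -78 °C, removal of the ortho isomer by chromatography) should give 3,5-bis(benzyloxy)-4-bromophenol F1. Silylation (TIPSCl, imidazole) gives [3,5-bis(benzyloxy)-4-bromophenoxy]tri(propan-2-yl)silane F2. Bromine–lithium exchange (n-BuLi, THF, -78 °C), which is faster than any deprotonation, then delivers aryllithium 9 with the position fixed by the halogen. The route is rejoined at 9 (ZnCl2, then the coupling of step 6).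

Step 10. The activated β-oxyphosphonium ester may undergo β-elimination to the cinnamate instead of substitution, and partial ionization at the benzylic carbon would erode the configuration. Fallback (an alcohol partner without an acidic α-hydrogen, the carboxyl group revealed afterwards): starting from 12, commercial 4-formylphenyl acetate is converted by Keck asymmetric allylation (allyltributylstannane, Ti(OiPr)4 and the BINOL enantiomer that gives the S alcohol) into 4-[(1S)-1-hydroxybut-3-en-1-yl]phenyl acetate F3. Mitsunobu etherification of 12 with F3 (inversion) should give tert-butyl (2Z)-3-{2-[4-({(1R)-1-[4-(acetyloxy)phenyl]but-3-en-1-yl}oxy)-2,6-bis(benzyloxy)phenyl]-4,5-bis(benzyloxy)phenyl}-3-[3,5-bis(benzyloxy)phenoxy]prop-2-enoate F4. Lemieux–Johnson cleavage of the terminal alkene (OsO4 cat., NaIO4, 2,6-lutidine; the hindered push–pull enol ether should react far more slowly) gives the aldehyde tert-butyl (2Z)-3-{2-[4-({(1R)-1-[4-(acetyloxy)phenyl]-3-oxopropyl}oxy)-2,6-bis(benzyloxy)phenyl]-4,5-bis(benzyloxy)phenyl}-3-[3,5-bis(benzyloxy)phenoxy]prop-2-enoate F5. Pinnick oxidation (NaClO2, NaH2PO4, 2-methylbut-2-ene) gives (3R)-3-[4-(acetyloxy)phenyl]-3-{3,5-bis(benzyloxy)-4-[4,5-bis(benzyloxy)-2-{(1Z)-1-[3,5-bis(benzyloxy)phenoxy]-3-tert-butoxy-3-oxoprop-1-en-1-yl}phenyl]phenoxy}propanoic acid F6. TFA then removes the remaining tert-butyl ester, and the route is rejoined at diacid 19 (TFAA stage of step 11).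

Step 11. The slower flavone closure may force longer acid exposure, during which the benzylic aryl ether could ionize (loss of configuration or elimination), benzyl groups could migrate, or one ring could remain open. Fallback (the two rings closed at different stages, so that only the fast closure is run in the presence of the stereocenter): starting from 7, TFA gives (2Z)-3-[4,5-bis(benzyloxy)-2-bromophenyl]-3-[3,5-bis(benzyloxy)phenoxy]prop-2-enoic acid F7. TFAA, which can be forced because no stereocenter is present, gives 5,7-bis(benzyloxy)-2-[4,5-bis(benzyloxy)-2-bromophenyl]-4H-chromen-4-one F8. Negishi coupling with arylzinc 10 gives 5,7-bis(benzyloxy)-2-[4,5-bis(benzyloxy)-2-{2,6-bis(benzyloxy)-4-[tri(propan-2-yl)silyloxy]phenyl}phenyl]-4H-chromen-4-one F9. Bu4NF/AcOH gives 5,7-bis(benzyloxy)-2-{4,5-bis(benzyloxy)-2-[2,6-bis(benzyloxy)-4-hydroxyphenyl]phenyl}-4H-chromen-4-one F10. Mitsunobu etherification with 17 gives tert-butyl (3R)-3-[4-(acetyloxy)phenyl]-3-{3,5-bis(benzyloxy)-4-[4,5-bis(benzyloxy)-2-(5,7-bis(benzyloxy)-4-oxo-4H-chromen-2-yl)phenyl]phenoxy}propanoate F11. TFA gives (3R)-3-[4-(acetyloxy)phenyl]-3-{3,5-bis(benzyloxy)-4-[4,5-bis(benzyloxy)-2-(5,7-bis(benzyloxy)-4-oxo-4H-chromen-2-yl)phenyl]phenoxy}propanoic acid F12. A single closure of the flavanone ring with TFAA at 0 °C then rejoins the route at 21.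

**Further compounds**

F1 | step 6 | 3,5-bis(benzyloxy)-4-bromophenol | Oc1cc(OCc2ccccc2)c(Br)c(OCc2ccccc2)c1
F2 | step 6 | [3,5-bis(benzyloxy)-4-bromophenoxy]tri(propan-2-yl)silane | CC(C)[Si](Oc1cc(OCc2ccccc2)c(Br)c(OCc2ccccc2)c1)(C(C)C)C(C)C
F3 | step 10 | 4-[(1S)-1-hydroxybut-3-en-1-yl]phenyl acetate | C=CC[C@@H](c1ccc(OC(C)=O)cc1)O
F4 | step 10 | tert-butyl (2Z)-3-{2-[4-({(1R)-1-[4-(acetyloxy)phenyl]but-3-en-1-yl}oxy)-2,6-bis(benzyloxy)phenyl]-4,5-bis(benzyloxy)phenyl}-3-[3,5-bis(benzyloxy)phenoxy]prop-2-enoate | C=CC[C@H](c1ccc(OC(C)=O)cc1)Oc1cc(OCc2ccccc2)c(-c2cc(OCc3ccccc3)c(OCc3ccccc3)cc2/C(Oc2cc(OCc3ccccc3)cc(OCc3ccccc3)c2)=C/C(=O)OC(C)(C)C)c(OCc2ccccc2)c1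
F5 | step 10 | tert-butyl (2Z)-3-{2-[4-({(1R)-1-[4-(acetyloxy)phenyl]-3-oxopropyl}oxy)-2,6-bis(benzyloxy)phenyl]-4,5-bis(benzyloxy)phenyl}-3-[3,5-bis(benzyloxy)phenoxy]prop-2-enoate | O=CC[C@H](c1ccc(OC(C)=O)cc1)Oc1cc(OCc2ccccc2)c(-c2cc(OCc3ccccc3)c(OCc3ccccc3)cc2/C(Oc2cc(OCc3ccccc3)cc(OCc3ccccc3)c2)=C/C(=O)OC(C)(C)C)c(OCc2ccccc2)c1
F6 | step 10 | (3R)-3-[4-(acetyloxy)phenyl]-3-{3,5-bis(benzyloxy)-4-[4,5-bis(benzyloxy)-2-{(1Z)-1-[3,5-bis(benzyloxy)phenoxy]-3-tert-butoxy-3-oxoprop-1-en-1-yl}phenyl]phenoxy}propanoic acid | OC(=O)C[C@H](c1ccc(OC(C)=O)cc1)Oc1cc(OCc2ccccc2)c(-c2cc(OCc3ccccc3)c(OCc3ccccc3)cc2/C(Oc2cc(OCc3ccccc3)cc(OCc3ccccc3)c2)=C/C(=O)OC(C)(C)C)c(OCc2ccccc2)c1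
F7 | step 11 | (2Z)-3-[4,5-bis(benzyloxy)-2-bromophenyl]-3-[3,5-bis(benzyloxy)phenoxy]prop-2-enoic acid | OC(=O)/C=C(\Oc1cc(OCc2ccccc2)cc(OCc2ccccc2)c1)c1cc(OCc2ccccc2)c(OCc2ccccc2)cc1Br
F8 | step 11 | 5,7-bis(benzyloxy)-2-[4,5-bis(benzyloxy)-2-bromophenyl]-4H-chromen-4-one | O=c1cc(-c2cc(OCc3ccccc3)c(OCc3ccccc3)cc2Br)oc2cc(OCc3ccccc3)cc(OCc3ccccc3)c12
F9 | step 11 | 5,7-bis(benzyloxy)-2-[4,5-bis(benzyloxy)-2-{2,6-bis(benzyloxy)-4-[tri(propan-2-yl)silyloxy]phenyl}phenyl]-4H-chromen-4-one | O=c1cc(-c2cc(OCc3ccccc3)c(OCc3ccccc3)cc2-c2c(OCc3ccccc3)cc(O[Si](C(C)C)(C(C)C)C(C)C)cc2OCc2ccccc2)oc2cc(OCc3ccccc3)cc(OCc3ccccc3)c12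
F10 | step 11 | 5,7-bis(benzyloxy)-2-{4,5-bis(benzyloxy)-2-[2,6-bis(benzyloxy)-4-hydroxyphenyl]phenyl}-4H-chromen-4-one | O=c1cc(-c2cc(OCc3ccccc3)c(OCc3ccccc3)cc2-c2c(OCc3ccccc3)cc(O)cc2OCc2ccccc2)oc2cc(OCc3ccccc3)cc(OCc3ccccc3)c12
F11 | step 11 | tert-butyl (3R)-3-[4-(acetyloxy)phenyl]-3-{3,5-bis(benzyloxy)-4-[4,5-bis(benzyloxy)-2-(5,7-bis(benzyloxy)-4-oxo-4H-chromen-2-yl)phenyl]phenoxy}propanoate | CC(C)(C)OC(=O)C[C@H](c1ccc(OC(C)=O)cc1)Oc1cc(OCc2ccccc2)c(-c2cc(OCc3ccccc3)c(OCc3ccccc3)cc2-c2cc(=O)c3c(OCc4ccccc4)cc(OCc4ccccc4)cc3o2)c(OCc2ccccc2)c1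
F12 | step 11 | (3R)-3-[4-(acetyloxy)phenyl]-3-{3,5-bis(benzyloxy)-4-[4,5-bis(benzyloxy)-2-(5,7-bis(benzyloxy)-4-oxo-4H-chromen-2-yl)phenyl]phenoxy}propanoic acid | OC(=O)C[C@H](c1ccc(OC(C)=O)cc1)Oc1cc(OCc2ccccc2)c(-c2cc(OCc3ccccc3)c(OCc3ccccc3)cc2-c2cc(=O)c3c(OCc4ccccc4)cc(OCc4ccccc4)cc3o2)c(OCc2ccccc2)c1
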